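The route rests on cutting the C4–C4a bond of the flavone, so that ring C is closed last by an intramolecular Friedel–Crafts acylation. The step exploits C4a, the one unsubstituted carbon of ring A, which lies ortho to O1 and to the C5 oxygen and para to the C7 oxygen and so attacks the activated C4 carboxyl carbon. In one operation it forms the pyranone and completes the hexasubstituted ring A with all three prenyl groups in place. The precursor is a (Z)-3-aryloxy-2-prenyl-3-arylacrylic acid with its four phenolic oxygens capped as allyl ethers, assembled by vinylic substitution of an enol triflate by 2,4-diprenylphloroglucinol.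

Key step: step 9

Remark on the chemistry: all four phenolic oxygens are carried as allyl ethers and the ester is methyl. Allyl ethers survive every basic step, so the 2'-oxygen of ring B is never free to lactonise onto the carboxyl carbon. They also donate well into ring A and come off at the end under neutral palladium catalysis, which cannot cyclise a prenyl group onto a neighbouring hydroxyl. The methyl ester eases hydrolysis of the hindered acrylate.

Step 1
Reactants: 1 phloroglucinol; 2 prenyl bromide
Product: 3 2,4-bis(3-methylbut-2-en-1-yl)benzene-1,3,5-triol (2,4-diprenylphloroglucinol)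
Conditions: 2 (2.1 equiv), KOH (2.2 equiv), H2O, 0 °C to rt; chromatography
Reagents that add atoms: none
Why: C-alkylation of the ambident phloroglucinol phenoxide, favoured in water where the oxygens are solvated; the second prenyl group enters one of the two equivalent remaining ring carbons, and the product is separated from mono- and triprenylated material.

Step 2
Reactants: 4 2,4-dihydroxyacetophenone
Product: 5 1-[2,4-bis(prop-2-en-1-yloxy)phenyl]ethan-1-one (2,4-bis(allyloxy)acetophenone)
Conditions: allyl bromide (2.5 equiv), K2CO3, DMF, 60 °C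
Reagents that add atoms: allyl bromide, C=CCBr
Why: Williamson ether synthesis on both phenols, with DMF and gentle heating to alkylate the hydrogen-bonded 2-hydroxyl as well.

Step 3
Reactants: 5 2,4-bis(allyloxy)acetophenone; 6 dimethyl carbonate
Product: 7 methyl 3-[2,4-bis(prop-2-en-1-yloxy)phenyl]-3-oxopropanoate
Conditions: NaH (2.5 equiv), 6 (excess), THF, reflux; then 1 M HCl, 0 °C
Reagents that add atoms: none
Why: Crossed Claisen condensation of the methyl ketone enolate with the carbonate, driven by deprotonation of the β-keto ester; with both phenols capped no 4-hydroxycoumarin can form.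

Step 4
Reactants: 7 methyl 3-[2,4-bis(allyloxy)phenyl]-3-oxopropanoate; 2 prenyl bromide
Product: 8 methyl 2-[2,4-bis(prop-2-en-1-yloxy)benzoyl]-5-methylhex-4-enoate (racemic)
Conditions: 2 (1.05 equiv), K2CO3, acetone, reflux
Reagents that add atoms: none
Why: Mono C-alkylation of the stabilised β-keto ester enolate by SN2 attack on the primary allylic bromide; the new stereocentre is formed racemic and is erased in step 5.

Step 5
Reactants: 8 methyl 2-[2,4-bis(allyloxy)benzoyl]-5-methylhex-4-enoate
Product: 9 methyl (Z)-3-[2,4-bis(prop-2-en-1-yloxy)phenyl]-2-(3-methylbut-2-en-1-yl)-3-[(trifluoromethanesulfonyl)oxy]prop-2-enoate (triflyloxy group cis to the ester)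
Conditions: NaH, CH2Cl2, 0 °C; Tf2O, −78 to 0 °C
Reagents that add atoms: trifluoromethanesulfonic anhydride, O=S(=O)(OS(=O)(=O)C(F)(F)F)C(F)(F)F
Why: O-sulfonylation of the β-keto ester enolate (enol triflate formation); the sodium chelate between enolate and ester oxygens fixes the Z geometry.

Step 6
Reactants: 9 the (Z)-enol triflate; 3 2,4-diprenylphloroglucinol
Product: 10 methyl (Z)-3-[2,4-bis(prop-2-en-1-yloxy)phenyl]-3-[3,5-dihydroxy-2,4-bis(3-methylbut-2-en-1-yl)phenoxy]-2-(3-methylbut-2-en-1-yl)prop-2-enoate (aryloxy group cis to the ester)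
Conditions: 3 (2 equiv), Cs2CO3 (1.2 equiv), DMF, 0 °C to rt, argon
Reagents that add atoms: none
Why: Nucleophilic vinylic substitution by addition–elimination at the β-carbon of the triflyloxy acrylate, with retention of geometry; the phenoxide comes from one of the two equivalent hydroxyls of 3 that flank its ring C–H, the hydroxyl between the two prenyl groups being too hindered, and excess 3 suppresses a second vinylation.

Step 7
Reactants: 10 the dihydroxy aryloxyacrylate
Product: 11 methyl (Z)-3-[2,4-bis(prop-2-en-1-yloxy)phenyl]-3-[3,5-bis(prop-2-en-1-yloxy)-2,4-bis(3-methylbut-2-en-1-yl)phenoxy]-2-(3-methylbut-2-en-1-yl)prop-2-enoate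
Conditions: allyl bromide (3 equiv), K2CO3, DMF, rt
Reagents that add atoms: allyl bromide, C=CCBr
Why: Williamson ether synthesis on the two remaining phenols, O-alkylation being favoured in a dipolar aprotic solvent; the enol ether and the ester are untouched.

Step 8
Reactants: 11 the tetraallyl methyl ester
Product: 12 (Z)-3-[2,4-bis(prop-2-en-1-yloxy)phenyl]-3-[3,5-bis(prop-2-en-1-yloxy)-2,4-bis(3-methylbut-2-en-1-yl)phenoxy]-2-(3-methylbut-2-en-1-yl)prop-2-enoic acid
Conditions: LiOH·H2O, THF/MeOH/H2O, 50 °C; then 1 M HCl to pH 4, 0 °C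
Reagents that add atoms: lithium hydroxide, [Li+].[OH-]
Why: Saponification of the methyl ester; the allyl ethers and the aryl enol ether are stable to hydroxide, the carboxylate resists further attack, and cold acidification only to pH 4 avoids protonating the enol ether.

Step 9
Reactants: 12 the (Z)-3-aryloxy-2-prenylacrylic acid
Product: 14 5,7-bis(prop-2-en-1-yloxy)-2-[2,4-bis(prop-2-en-1-yloxy)phenyl]-3,6,8-tris(3-methylbut-2-en-1-yl)-4H-chromen-4-one (artelasticin tetraallyl ether), via mixed trifluoroacetic anhydride 13 (not isolated)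
Conditions: (CF3CO)2O (2 equiv), CH2Cl2, 0 °C
Reagents that add atoms: trifluoroacetic anhydride, O=C(OC(=O)C(F)(F)F)C(F)(F)F (its trifluoroacetyl group is held only in intermediate 13 and leaves again as trifluoroacetic acid)
Why: The anhydride converts the acid into mixed anhydride 13, whose acyl carbon (the future C4) is attacked by C4a of ring A in an electrophilic aromatic substitution, and loss of the C4a proton and of trifluoroacetate should give the chromone. This is an intramolecular Friedel–Crafts acylation, the reaction type by which 3-aryloxyacrylic and 3-aryloxycinnamic acids are closed to chromones and flavones. Ring C closes in a 6-exo-trig mode at the acyl carbon, and no stereocentre is formed. Site selectivity needs no control element, because C4a is the only ring-A carbon that still bears hydrogen. It lies ortho to O1 and to the C5 allyloxy group and para to the C7 allyloxy group, so the mixed anhydride should suffice without a Lewis acid and the seven alkenes should be spared. The Z alkene holds the aryloxy ring and the acyl carbon on the same side, and ring B cannot compete, since its 2'-oxygen is capped and its free ortho carbon C6' is meta to both of its oxygens.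

Step 10
Reactants: 14 artelasticin tetraallyl ether
Product: 15 artelasticin, 2-(2,4-dihydroxyphenyl)-5,7-dihydroxy-3,6,8-tris(3-methylbut-2-en-1-yl)-4H-chromen-4-one
Conditions: Pd(PPh3)4 (10 mol %), morpholine (20 equiv), THF, rt, argon
Reagents that add atoms: none
Why: Tsuji–Trost-type deallylation, in which zerovalent palladium ionises each aryl allyl ether to a π-allyl complex and a phenoxide and morpholine captures the allyl group; the carbon-bound prenyl groups cannot ionise and no acid is present to cyclise them onto the freed hydroxyls.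

Compound list
1 | phloroglucinol (benzene-1,3,5-triol) | Oc1cc(O)cc(O)c1 | starting material
2 | prenyl bromide (1-bromo-3-methylbut-2-ene) | CC(C)=CCBr | starting material
3 | 2,4-bis(3-methylbut-2-en-1-yl)benzene-1,3,5-triol | CC(C)=CCc1c(O)cc(O)c(CC=C(C)C)c1O | intermediate
4 | 2,4-dihydroxyacetophenone | CC(=O)c1ccc(O)cc1O | starting material
5 | 1-[2,4-bis(prop-2-en-1-yloxy)phenyl]ethan-1-one | CC(=O)c1ccc(OCC=C)cc1OCC=C | intermediate
6 | dimethyl carbonate | COC(=O)OC | starting material
7 | methyl 3-[2,4-bis(prop-2-en-1-yloxy)phenyl]-3-oxopropanoate | COC(=O)CC(=O)c1ccc(OCC=C)cc1OCC=C | intermediate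
8 | methyl 2-[2,4-bis(prop-2-en-1-yloxy)benzoyl]-5-methylhex-4-enoate (racemic) | COC(=O)C(CC=C(C)C)C(=O)c1ccc(OCC=C)cc1OCC=C | intermediate
9 | methyl (Z)-3-[2,4-bis(prop-2-en-1-yloxy)phenyl]-2-(3-methylbut-2-en-1-yl)-3-[(trifluoromethanesulfonyl)oxy]prop-2-enoate | COC(=O)/C(CC=C(C)C)=C(\OS(=O)(=O)C(F)(F)F)c1ccc(OCC=C)cc1OCC=C | intermediate
10 | methyl (Z)-3-[2,4-bis(prop-2-en-1-yloxy)phenyl]-3-[3,5-dihydroxy-2,4-bis(3-methylbut-2-en-1-yl)phenoxy]-2-(3-methylbut-2-en-1-yl)prop-2-enoate | COC(=O)/C(CC=C(C)C)=C(\Oc1cc(O)c(CC=C(C)C)c(O)c1CC=C(C)C)c1ccc(OCC=C)cc1OCC=C | intermediate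
11 | methyl (Z)-3-[2,4-bis(prop-2-en-1-yloxy)phenyl]-3-[3,5-bis(prop-2-en-1-yloxy)-2,4-bis(3-methylbut-2-en-1-yl)phenoxy]-2-(3-methylbut-2-en-1-yl)prop-2-enoate | COC(=O)/C(CC=C(C)C)=C(\Oc1cc(OCC=C)c(CC=C(C)C)c(OCC=C)c1CC=C(C)C)c1ccc(OCC=C)cc1OCC=C | intermediate
12 | (Z)-3-[2,4-bis(prop-2-en-1-yloxy)phenyl]-3-[3,5-bis(prop-2-en-1-yloxy)-2,4-bis(3-methylbut-2-en-1-yl)phenoxy]-2-(3-methylbut-2-en-1-yl)prop-2-enoic acid | OC(=O)/C(CC=C(C)C)=C(\Oc1cc(OCC=C)c(CC=C(C)C)c(OCC=C)c1CC=C(C)C)c1ccc(OCC=C)cc1OCC=C | intermediate
13 | mixed anhydride of acid 12 with trifluoroacetic acid (Z alkene retained) | O=C(OC(=O)C(F)(F)F)/C(CC=C(C)C)=C(\Oc1cc(OCC=C)c(CC=C(C)C)c(OCC=C)c1CC=C(C)C)c1ccc(OCC=C)cc1OCC=C | intermediate (not isolated)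
14 | 5,7-bis(prop-2-en-1-yloxy)-2-[2,4-bis(prop-2-en-1-yloxy)phenyl]-3,6,8-tris(3-methylbut-2-en-1-yl)-4H-chromen-4-one | CC(C)=CCc1c(OCC=C)c(CC=C(C)C)c2oc(-c3ccc(OCC=C)cc3OCC=C)c(CC=C(C)C)c(=O)c2c1OCC=C | intermediate
15 | artelasticin, 2-(2,4-dihydroxyphenyl)-5,7-dihydroxy-3,6,8-tris(3-methylbut-2-en-1-yl)-4H-chromen-4-one | CC(C)=CCc1c(O)c(CC=C(C)C)c2oc(-c3ccc(O)cc3O)c(CC=C(C)C)c(=O)c2c1O | target

Total step count: 10. Longest linear sequence: 9 steps (steps 2 to 10, from 4).

Steps most likely to fail

Step 9. The trifluoroacetic acid set free may protonate a prenyl alkene, after which a neighbouring allyloxy oxygen captures the tertiary cation with loss of its allyl group. The anhydride may also transfer its trifluoroacetyl group to C4a instead of closing the ring. The fallback activates the acid without any Brønsted acid. Setting out from 12, 1-chloro-N,N,2-trimethylprop-1-en-1-amine in CH2Cl2 at 0 °C should give, under neutral conditions, the acid chloride (Z)-3-[2,4-bis(prop-2-en-1-yloxy)phenyl]-3-[3,5-bis(prop-2-en-1-yloxy)-2,4-bis(3-methylbut-2-en-1-yl)phenoxy]-2-(3-methylbut-2-en-1-yl)prop-2-enoyl chloride F1. AgOTf with 2,6-di-tert-butyl-4-methylpyridine in CH2Cl2 at −40 °C then abstracts chloride, the acyl triflate acylates C4a, and the hindered pyridine takes up the triflic acid. The same C4–C4a bond is formed and the route is rejoined at 14.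

Step 6. The phenoxide may attack the sulfur of the triflate faster than the hindered, fully substituted β-carbon, which transfers the triflyl group and returns the β-keto ester. Reaction through the ring carbon of 3 or at both equivalent hydroxyls may also intrude. The fallback uses a sulfonate whose sulfur is far less electrophilic and which therefore tolerates heating. Setting out from 8, TsCl, N-methylimidazole and LiOH should give, through the lithium chelate, the enol tosylate methyl (Z)-3-[2,4-bis(prop-2-en-1-yloxy)phenyl]-2-(3-methylbut-2-en-1-yl)-3-[(4-methylbenzenesulfonyl)oxy]prop-2-enoate F2. Its addition–elimination with 3 and Cs2CO3 in DMF at 60 °C rejoins the route at 10.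

Step 1. The alkylation may not stop cleanly at two ring carbons, so that mono-, tri-, O-alkylated and geminally dialkylated material forms alongside the wanted product. The fallback fixes the positions by directed ortho-metalation. Setting out from 1, MOMCl and NaH in DMF should give 1,3,5-tris(methoxymethoxy)benzene F3. Lithiation between two methoxymethoxy groups (n-BuLi, THF, 0 °C), transmetalation with CuBr·SMe2 and alkylation with 2 should give 1,3,5-tris(methoxymethoxy)-2-(3-methylbut-2-en-1-yl)benzene F4. A second round of the same operations, at either of the two equivalent remaining positions, should give 1,3,5-tris(methoxymethoxy)-2,4-bis(3-methylbut-2-en-1-yl)benzene F5. Dilute HCl in MeOH at rt removes the three acetals and rejoins the route at 3.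

Further compounds
F1 | step 9 | (Z)-3-[2,4-bis(prop-2-en-1-yloxy)phenyl]-3-[3,5-bis(prop-2-en-1-yloxy)-2,4-bis(3-methylbut-2-en-1-yl)phenoxy]-2-(3-methylbut-2-en-1-yl)prop-2-enoyl chloride | O=C(Cl)/C(CC=C(C)C)=C(\Oc1cc(OCC=C)c(CC=C(C)C)c(OCC=C)c1CC=C(C)C)c1ccc(OCC=C)cc1OCC=C
F2 | step 6 | methyl (Z)-3-[2,4-bis(prop-2-en-1-yloxy)phenyl]-2-(3-methylbut-2-en-1-yl)-3-[(4-methylbenzenesulfonyl)oxy]prop-2-enoate | COC(=O)/C(CC=C(C)C)=C(\OS(=O)(=O)c1ccc(C)cc1)c1ccc(OCC=C)cc1OCC=C
F3 | step 1 | 1,3,5-tris(methoxymethoxy)benzene | COCOc1cc(OCOC)cc(OCOC)c1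
F4 | step 1 | 1,3,5-tris(methoxymethoxy)-2-(3-methylbut-2-en-1-yl)benzene | COCOc1cc(OCOC)c(CC=C(C)C)c(OCOC)c1
F5 | step 1 | 1,3,5-tris(methoxymethoxy)-2,4-bis(3-methylbut-2-en-1-yl)benzene | COCOc1cc(OCOC)c(CC=C(C)C)c(OCOC)c1CC=C(C)C
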